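## Retrosynthetic overview
1. The target (9) comes from regioselective acylation of pentaol 6: isovalerate at C1-OH and C11-OH, then acetate at C10-OH.
2. Pentaol 6 comes from DIBAL global reduction of diol diacetate 5, which reduces the C11 methyl ester to CH₂OH and removes both acetates.
3. Diol 5 (7β-OH, 8α-OH, C10 β) comes from acid-promoted, acetate-assisted opening of the 7β,8β-epoxide 4. Attack at C8 occurs with inversion.
4. Epoxide 4 comes from electrochemical Mn-oxo epoxidation of genipin diacetate 3 on the convex β-face. This is the key step. (–)-Genipin supplies C1, C5 and C9, and the only new ring is this epoxide, which is opened in the next step.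

**Assumptions**
- Genipin is bought as natural (–)-genipin, drawn as the 1β-lactol.
- I checked the target SMILES against genipin: C1, C5 and C9 have the same configuration as in genipin. C7 (β-OH) and C8 (α-OH, β-CH₂OAc) must therefore be set by the route.

## Route

**Step 1**
Reactants: **1** (–)-genipin; **2** acetic anhydride
Product: **3** genipin 1β,10-diacetate
Conditions: Ac₂O (3 equiv), pyridine, DMAP (0.1 equiv), CH₂Cl₂, 0 °C → rt, 3 h
Reagents that add atoms: acetic anhydride, CC(=O)OC(C)=O
Why: Standard O-acetylation of the primary allylic alcohol and the lactol (acylation). It masks the lactol against anodic oxidation and installs the 10-OAc needed for neighbouring-group participation in step 3. The C1 anomeric centre is re-set later (step 5).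

**Step 2**
Reactants: **3** genipin 1β,10-diacetate
Product: **4** 7β,8β-epoxide of 3 (C10 on the α-face)
Conditions: Mn(OTf)₂ (5 mol %), 2,2'-bipyridine (10 mol %), AcOH/NaOAc (0.5 equiv each), LiClO₄ (0.1 M), MeCN/H₂O 9:1, undivided cell, graphite-felt anode / Pt cathode, constant current 8 mA, 25 °C, about 2.5 F/mol; neutral work-up (aq. NaHCO₃, EtOAc)
Reagents that add atoms: water, O
Why: Proposed new method: anodic oxidation of Mn(II)/bipyridine in aqueous MeCN gives a Mn(IV)=O species, and H⁺ is reduced to H₂ at the cathode, so the net change is alkene + H₂O → epoxide + H₂. The oxo is transferred to the convex β-face of the C7=C8 bond, the face bearing H-5 and H-9, because the pyran ring (C1 and C4 on the α-face) shields the concave face. This sets C7 and C8 as the 7β,8β-epoxide. The push–pull C3=C4 enol ether, deactivated by the C11 ester, and the acetylated acetal should survive. The closest known reactions are Mn-catalysed electro-epoxidation of simple alkenes and Mn-oxo epoxidation of trisubstituted cyclopentenes. I have not seen them used on an iridoid with an allylic acetoxymethyl group.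

**Step 3**
Reactants: **4** epoxide
Product: **5** methyl 1β,10-diacetoxy-7β,8α-dihydroxy-iridoid-3-ene-11-oate (5β-H, 9β-H; the C8-OH/C10-OAc regioisomer is expected to dominate)
Conditions: PPTS (0.3 equiv), MeCN/H₂O 9:1, 50 °C, 6 h
Reagents that add atoms: water, O
Why: This is acid-promoted neighbouring-group epoxide opening (Winstein-type acetoxonium pathway, as in epoxy-acetate to trans-diol monoacetate conversions). The carbonyl O of the 10-acetate attacks the protonated epoxide at tertiary C8 from the α-face, anti to the breaking C8–O bond. This is a 5-exo closure with inversion at C8 and gives a spiro-1,3-dioxolan-2-ylium ion, which places C10 on the β-face. C7 keeps its β-oxygen, so the net result is anti-opening with 7β-OH and 8α-OH. Water adds to the cation and the orthoacid collapses to the hydroxy-acetate. Any 8-OAc/10-OH regioisomer converges in step 4, where all acetates are removed.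

**Step 4**
Reactants: **5** diol diacetate
Product: **6** iridoid-3-ene-1β,7β,8α,10,11-pentol (5β-H, 9β-H)
Conditions: DIBAL-H (12 equiv), CH₂Cl₂, –78 → 0 °C, 3 h; Rochelle salt work-up
Reagents that add atoms: none (hydride adds only hydrogen)
Why: DIBAL reduces the conjugated methyl ester to the allylic alcohol and cleaves both acetates by acyl–O reduction (ester reduction). The lactol is held as an aluminium lactolate, as in DIBAL reduction of lactones, and no carbon stereocentre except the anomeric C1 is touched.

**Step 5**
Reactants: **6** pentaol; **7** isovaleryl chloride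
Product: **8** 1β,11-bis(isovaleryloxy)-iridoid-3-ene-7β,8α,10-triol
Conditions: isovaleryl chloride (2.3 equiv), pyridine (6 equiv), CH₂Cl₂, –20 → 0 °C, 4 h, no DMAP
Reagents that add atoms: isovaleryl chloride, CC(C)CC(=O)Cl
Why: Acid chloride/pyridine acylation favours the accessible lactol 1-OH and the primary allylic 11-OH over the neopentyl 10-OH, the hindered secondary 7-OH and the tertiary 8-OH. The anomeric C1 centre is set under Curtin–Hammett control with the lactol equilibrating. The 1β anomer is favoured by the anomeric effect and the cis-fused bicycle, and any minor α-anomer is removed chromatographically.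

**Step 6**
Reactants: **8** triol; **2** acetic anhydride
Product: **9** target, 10-acetoxy-1β,11-bis(isovaleryloxy)-iridoid-3-ene-7β,8α-diol
Conditions: Ac₂O (1.2 equiv), pyridine, CH₂Cl₂, –10 → 0 °C, 2 h
Reagents that add atoms: acetic anhydride, CC(=O)OC(C)=O
Why: Mild acetylation without DMAP is selective for the remaining primary 10-OH over the hindered secondary 7-OH and the tertiary 8-OH. The isovalerates and the stereocentres are unchanged.

## Compound list
1 | (–)-genipin, methyl (1R,4aS,7aS)-1-hydroxy-7-(hydroxymethyl)-1,4a,5,7a-tetrahydrocyclopenta[c]pyran-4-carboxylate | COC(=O)C1=CO[C@H]([C@H]2[C@@H]1CC=C2CO)O | starting material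
2 | acetic anhydride | CC(=O)OC(C)=O | starting material (reagent)
3 | genipin 1β,10-diacetate | CC(=O)OCC1=CC[C@@H]2C(C(=O)OC)=CO[C@@H](OC(C)=O)[C@H]12 | intermediate
4 | 7β,8β-epoxide of 3 (C10 on the α-face) | CC(=O)OC[C@]12O[C@H]1C[C@@H]3C(C(=O)OC)=CO[C@@H](OC(C)=O)[C@H]23 | intermediate
5 | methyl 1β,10-diacetoxy-7β,8α-dihydroxy-iridoid-3-ene-11-oate | CC(=O)OC[C@]1(O)[C@H]2[C@H](OC(C)=O)OC=C(C(=O)OC)[C@H]2C[C@@H]1O | intermediate
6 | iridoid-3-ene-1β,7β,8α,10,11-pentol | OC[C@]1(O)[C@H]2[C@H](O)OC=C(CO)[C@H]2C[C@@H]1O | intermediate
7 | isovaleryl chloride | CC(C)CC(=O)Cl | starting material (reagent)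
8 | 1β,11-bis(isovaleryloxy)-iridoid-3-ene-7β,8α,10-triol | OC[C@]1(O)[C@H]2[C@H](OC(=O)CC(C)C)OC=C(COC(=O)CC(C)C)[C@H]2C[C@@H]1O | intermediate
9 | target (CID42638123) | CC(=O)OC[C@]1(O)[C@H]2[C@H](OC(=O)CC(C)C)OC=C(COC(=O)CC(C)C)[C@H]2C[C@@H]1O | target

## Totals
Total steps: 6. Longest linear sequence: 6 steps, all linear.

## Three steps most likely to fail
1. **Step 2 (the proposed new step: electro-epoxidation).**
   - Risks: Mn=O allylic C–H oxidation at C6 or C9, over-oxidation, poor facial selectivity, or epoxide opening in the cell.
   - Fallback (known chemistry): epoxidise **3** with DMDO (acetone, CH₂Cl₂, 0 °C) or with mCPBA/NaHCO₃ to give the same epoxide **4**, then continue with step 3.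
2. **Steps 5 and 6: regioselectivity and the C1 anomer.**
   - Risk: some acylation at 10-OH or 7-OH, or an α/β mixture at C1.
   - Fallback: reverse the acylation order. Convert pentaol **6** to its cyclic orthoacetate (MeC(OMe)₃, PPTS) and open it with aqueous AcOH to install the 10-OAc first. Then bis-isovalerylate the 1-OH and 11-OH with isovaleryl chloride/pyridine at –20 °C, so the neopentyl 10-OH no longer competes.
3. **Step 4: DIBAL on the polyoxygenated lactol-containing substrate.**
   - Risks: incomplete ester reduction, or over-reduction through the ring-opened lactol.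
   - Fallback: hydrolyse all esters (LiOH, THF/H₂O, 0 °C) to the acid, then reduce via the mixed anhydride (ClCO₂Et, NMM; then NaBH₄, THF/MeOH, –10 °C) to reach the same pentaol **6**.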